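## Retrosynthetic overview

1. The quinone is taken back to a 2-methyl-6-alkylphenol: the second ring oxygen is added last by para-oxidation, after the acetonide is removed.
2. The phenol ring is cut into 2-methylfuran and a terminal alkyne (gold-catalysed furan–yne benzannulation). Ring bonds C2–C3 and C1–C6 form together and the furan oxygen moves to C1. Enabling feature: ring C1 (C=O) lies between the chain-bearing C2 and the methyl-bearing C6, and C3, C4, C5 carry no carbon substituent. So C3–C6 plus the methyl is the skeleton of 2-methylfuran, and C1–C2 plus the ring-bound CH2 is a terminal alkyne.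
3. The E-configured 2-alkylidene-1,3-diol (C10′=C11′, CH2OH on C11′, OH on C12′) comes from an (R)-propargylic alcohol by hydroxyl-directed trans-hydrostannation, iodination and Stille hydroxymethylation. C12′ is set by asymmetric transfer hydrogenation of an ynone.
4. The ynone comes from a terminal alkyne and a Weinreb amide. The alkyne comes from geranyl bromide by alkynylation at C1′, SeO2 oxidation at C8′ and three-carbon propargylation.
5. Rings: a temporary 1,3-dioxane (acetonide, step 12, removed in step 15) is made first; the only ring of the target, the carbocycle, is made in step 14.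

Key step: step 14

Remark: the ring is numbered C1 (carbonyl between the two substituted carbons), C2 (chain-bearing), C3 (CH), C4 (second carbonyl), C5 (CH), C6 (methyl-bearing). The side chain is C1′ (ring CH2) to C16′. Read from the SMILES, the stereocentre C12′ is R and the C2′, C6′ and C10′ alkenes are all E.

## Route

Step 1
Reactants: 1 geranyl bromide; 2 ethynyl(triisopropyl)silane
Product: 3 (E)-(5,9-dimethyldeca-4,8-dien-1-yn-1-yl)triisopropylsilane
Conditions: CuI (10 mol %), Bu4NI (10 mol %), K2CO3, DMF, 25 °C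
Reagents that add atoms: none
Why: Copper-acetylide allylic substitution at the unhindered primary carbon of the allylic bromide should give the skipped 1,4-enyne with the E-alkene untouched; no stereocentre is formed.

Step 2
Reactants: 3 (E)-(5,9-dimethyldeca-4,8-dien-1-yn-1-yl)triisopropylsilane
Product: 4 (2E,6E)-2,6-dimethyl-10-(triisopropylsilyl)deca-2,6-dien-9-yn-1-ol
Conditions: SeO2 (0.5 equiv), t-BuOOH (3 equiv), salicylic acid (cat.), CH2Cl2, 0 → 25 °C
Reagents that add atoms: selenium dioxide, O=[Se]=O (oxygen carrier); tert-butyl hydroperoxide, CC(C)(C)OO (terminal oxidant)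
Why: SeO2 allylic oxidation (ene reaction, then [2,3]-sigmatropic shift) should select the E-methyl group of the terminal, most electron-rich trisubstituted alkene and give the E-allylic alcohol.

Step 3
Reactants: 4 (2E,6E)-2,6-dimethyl-10-(triisopropylsilyl)deca-2,6-dien-9-yn-1-ol
Product: 5 [(4E,8E)-10-bromo-5,9-dimethyldeca-4,8-dien-1-yn-1-yl]triisopropylsilane
Conditions: CBr4, PPh3, CH2Cl2, 0 °C
Reagents that add atoms: carbon tetrabromide, BrC(Br)(Br)Br
Why: Appel reaction; SN2 displacement of the alkoxyphosphonium by bromide should convert the primary allylic alcohol without allylic transposition or loss of alkene geometry.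

Step 4
Reactants: 5 [(4E,8E)-10-bromo-5,9-dimethyldeca-4,8-dien-1-yn-1-yl]triisopropylsilane; 6 1-(trimethylsilyl)propyne
Product: 8 (4E,8E)-5,9-dimethyl-1-(triisopropylsilyl)-13-(trimethylsilyl)trideca-4,8-diene-1,12-diyne, via lithiated 1-(trimethylsilyl)propyne 7 (not isolated)
Conditions: 6, n-BuLi, TMEDA, THF, −78 → −20 °C; then 5, −78 → 0 °C
Reagents that add atoms: n-butyllithium, [Li]CCCC (lithium of intermediate 7 only)
Why: SN2 alkylation of the primary allylic bromide by the silyl-capped propargylic organolithium adds C9′–C11′; the silyl group should suppress allenyl coupling.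

Step 5
Reactants: 8 (4E,8E)-5,9-dimethyl-1-(triisopropylsilyl)-13-(trimethylsilyl)trideca-4,8-diene-1,12-diyne
Product: 9 [(4E,8E)-5,9-dimethyltrideca-4,8-diene-1,12-diyn-1-yl]triisopropylsilane
Conditions: K2CO3 (0.3 equiv), MeOH/THF, 25 °C
Reagents that add atoms: none
Why: Base-catalysed protodesilylation should cleave only the alkynyl–SiMe3 bond, because the bulky triisopropylsilyl alkyne is inert to carbonate in methanol.

Step 6
Reactants: 10 4-methylpent-3-enoic acid; 11 N,O-dimethylhydroxylamine hydrochloride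
Product: 12 N-methoxy-N,4-dimethylpent-3-enamide
Conditions: EDC·HCl, N-methylmorpholine, CH2Cl2, 0 → 25 °C
Reagents that add atoms: none
Why: Carbodiimide amide coupling under mild, weakly basic conditions should form the Weinreb amide without moving the β,γ-alkene into conjugation.

Step 7
Reactants: 9 [(4E,8E)-5,9-dimethyltrideca-4,8-diene-1,12-diyn-1-yl]triisopropylsilane; 12 N-methoxy-N,4-dimethylpent-3-enamide
Product: 14 (10E,14E)-2,10,14-trimethyl-18-(triisopropylsilyl)octadeca-2,10,14-triene-6,17-diyn-5-one, via lithium acetylide 13 (not isolated)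
Conditions: 9, n-BuLi, THF, −78 °C; then 12, −78 → −20 °C; AcOH quench at −78 °C
Reagents that add atoms: n-butyllithium, [Li]CCCC (lithium of intermediate 13 only)
Why: Weinreb ketone synthesis; the acetylide should add once, and the chelated tetrahedral intermediate collapses only on the cold acidic quench, which should also prevent base-mediated isomerisation of the skipped enone.

Step 8
Reactants: 14 (10E,14E)-2,10,14-trimethyl-18-(triisopropylsilyl)octadeca-2,10,14-triene-6,17-diyn-5-one
Product: 15 (5R,10E,14E)-2,10,14-trimethyl-18-(triisopropylsilyl)octadeca-2,10,14-triene-6,17-diyn-5-ol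
Conditions: Ru[(R,R)-TsNCHPhCHPhNH](p-cymene) (preformed 16-electron amido complex, 2 mol %), i-PrOH, 25 °C
Reagents that add atoms: none
Why: Noyori asymmetric transfer hydrogenation of an alkynyl ketone; the alkynyl group takes the site an aryl group normally occupies in the six-membered Ru–H/N–H transition state, so the (R,R)-catalyst should give the (R)-carbinol, which is the C12′ stereocentre.

Step 9
Reactants: 15 (5R,10E,14E)-2,10,14-trimethyl-18-(triisopropylsilyl)octadeca-2,10,14-triene-6,17-diyn-5-ol
Product: 16 (5R,6Z,10E,14E)-2,10,14-trimethyl-6-(tributylstannyl)-18-(triisopropylsilyl)octadeca-2,6,10,14-tetraen-17-yn-5-ol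
Conditions: [Cp*RuCl]4 (1.5 mol %), Bu3SnH (1.1 equiv, slow addition), CH2Cl2, 25 °C
Reagents that add atoms: tributyltin hydride, CCCC[SnH](CCCC)CCCC
Why: Hydroxyl-directed ruthenium-catalysed trans-hydrostannation; hydrogen bonding of the free OH to the Ru–Cl unit should put tin on the alkyne carbon next to the carbinol and hydrogen anti to it, which fixes the alkene geometry (tin cis to the C9′ chain), while the hindered, undirected silyl alkyne should react far more slowly.

Step 10
Reactants: 16 (5R,6Z,10E,14E)-2,10,14-trimethyl-6-(tributylstannyl)-18-(triisopropylsilyl)octadeca-2,6,10,14-tetraen-17-yn-5-ol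
Product: 17 (5R,6Z,10E,14E)-6-iodo-2,10,14-trimethyl-18-(triisopropylsilyl)octadeca-2,6,10,14-tetraen-17-yn-5-ol
Conditions: I2 (1.05 equiv), CH2Cl2, 0 °C
Reagents that add atoms: iodine, II
Why: Iododestannylation (electrophilic ipso-substitution) should proceed with retention of alkene geometry.

Step 11
Reactants: 17 (5R,6Z,10E,14E)-6-iodo-2,10,14-trimethyl-18-(triisopropylsilyl)octadeca-2,6,10,14-tetraen-17-yn-5-ol; 18 (tributylstannyl)methanol
Product: 19 (5R,6E,10E,14E)-6-(hydroxymethyl)-2,10,14-trimethyl-18-(triisopropylsilyl)octadeca-2,6,10,14-tetraen-17-yn-5-ol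
Conditions: Pd(PPh3)4 (10 mol %), 1,4-dioxane, 90 °C
Reagents that add atoms: none
Why: Stille cross-coupling with the hydroxymethyl stannane should transfer CH2OH to the alkenyl iodide with retention, completing the E-2-alkylidene-1,3-diol.

Step 12
Reactants: 19 (5R,6E,10E,14E)-6-(hydroxymethyl)-2,10,14-trimethyl-18-(triisopropylsilyl)octadeca-2,6,10,14-tetraen-17-yn-5-ol
Product: 20 (4R,5E)-5-[(4E,8E)-4,8-dimethyl-12-(triisopropylsilyl)dodeca-4,8-dien-11-yn-1-ylidene]-2,2-dimethyl-4-(3-methylbut-2-en-1-yl)-1,3-dioxane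
Conditions: 2,2-dimethoxypropane, PPTS (cat.), CH2Cl2, 25 °C
Reagents that add atoms: 2,2-dimethoxypropane, COC(C)(C)OC
Why: Acid-catalysed transketalisation should tie the 1,3-diol into a six-membered isopropylidene acetal that masks both hydroxyls for the gold step; no stereocentre is touched.

Step 13
Reactants: 20 (4R,5E)-5-[(4E,8E)-4,8-dimethyl-12-(triisopropylsilyl)dodeca-4,8-dien-11-yn-1-ylidene]-2,2-dimethyl-4-(3-methylbut-2-en-1-yl)-1,3-dioxane
Product: 21 (4R,5E)-5-[(4E,8E)-4,8-dimethyldodeca-4,8-dien-11-yn-1-ylidene]-2,2-dimethyl-4-(3-methylbut-2-en-1-yl)-1,3-dioxane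
Conditions: Bu4NF·3H2O, THF, 0 → 25 °C
Reagents that add atoms: none
Why: Fluoride-mediated protodesilylation of the alkynylsilane should free the terminal alkyne; the acetonide is inert to fluoride.

Step 14
Reactants: 21 (4R,5E)-5-[(4E,8E)-4,8-dimethyldodeca-4,8-dien-11-yn-1-ylidene]-2,2-dimethyl-4-(3-methylbut-2-en-1-yl)-1,3-dioxane; 22 2-methylfuran
Product: 25 2-{(2E,6E,10E)-10-[(4R)-2,2-dimethyl-4-(3-methylbut-2-en-1-yl)-1,3-dioxan-5-ylidene]-3,7-dimethyldeca-2,6-dien-1-yl}-6-methylphenol, via oxepine 23 (not isolated), via benzene oxide 24 (not isolated)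
Conditions: 2-methylfuran (10 equiv), (IPr)AuCl (5 mol %), AgSbF6 (5 mol %), CH2Cl2, 25 °C, dark; IPr = 1,3-bis(2,6-diisopropylphenyl)imidazol-2-ylidene
Reagents that add atoms: none
Why: Proposed new method: the cationic monovalent gold centre π-activates the terminal alkyne of 21, the unsubstituted α-carbon of 2-methylfuran attacks its internal carbon to give a cyclopropyl gold carbene, the furan C–O bond opens to a (Z)-dienone gold carbene, and the ketone oxygen adds to the carbene carbon to release oxepine 23. The carbocycle, the only ring closed, forms by thermal 6π-disrotatory electrocyclisation of 23 to benzene oxide 24, which joins the former terminal alkyne carbon to the methyl-bearing furan carbon; the epoxide then ionises at that tertiary carbon and loses a proton to give phenol 25 with the furan oxygen on the former alkyne terminus. Closest known reaction type: the gold-catalysed furan–yne phenol synthesis (Hashmi phenol synthesis), routine in tethered form and shown between separate partners for 2-alkylfurans with arylacetylenes; an unactivated aliphatic 1,4-enynyl alkyne carrying a polyene and an allylic acetal has not been shown, hence the label. No stereocentre is formed, and the C12′ centre and the three E-alkenes are spectators. The step needs attack through furan C5 and not the methyl-bearing C2, bond formation at the internal alkyne carbon, and epoxide opening toward the methyl carbon; these should be secured by the lower hindrance of the free α-position, by Markovnikov polarisation of the gold–alkyne complex, and by the tertiary, doubly allylic cation that only this opening gives. Chemoselectivity over the chain alkenes rests on the large excess of the far more nucleophilic furan and on the 1,4-relationship of the nearest alkene to the alkyne, which allows no strain-free enyne cyclisation.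

Step 15
Reactants: 25 2-{(2E,6E,10E)-10-[(4R)-2,2-dimethyl-4-(3-methylbut-2-en-1-yl)-1,3-dioxan-5-ylidene]-3,7-dimethyldeca-2,6-dien-1-yl}-6-methylphenol
Product: 26 2-[(2E,6E,10E,12R)-12-hydroxy-11-(hydroxymethyl)-3,7,15-trimethylhexadeca-2,6,10,14-tetraen-1-yl]-6-methylphenol
Conditions: PPTS (0.2 equiv), MeOH, 25 °C
Reagents that add atoms: none
Why: Acid-catalysed acetal exchange with methanol should release the 1,3-diol under conditions too mild to ionise the allylic alcohols or to cyclise the ortho-allyl phenol.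

Step 16
Reactants: 26 2-[(2E,6E,10E,12R)-12-hydroxy-11-(hydroxymethyl)-3,7,15-trimethylhexadeca-2,6,10,14-tetraen-1-yl]-6-methylphenol
Product: 27 2-[(2E,6E,10E,12R)-12-hydroxy-11-(hydroxymethyl)-3,7,15-trimethylhexadeca-2,6,10,14-tetraen-1-yl]-6-methylcyclohexa-2,5-diene-1,4-dione (CNP0201434.1)
Conditions: (KSO3)2NO (2.5 equiv), KH2PO4 buffer, acetone/H2O, 0 → 25 °C
Reagents that add atoms: potassium nitrosodisulfonate, [K+].[K+].[O-]S(=O)(=O)N([O])S(=O)(=O)[O-]
Why: Teuber oxidation; the nitroxyl radical should oxidise the phenol to a phenoxyl radical that is trapped at the free para-position, and loss of the imidodisulfonate gives the para-quinone, with both ortho positions blocked so that no ortho-quinone can form.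

## Compound list

1 | geranyl bromide, (2E)-1-bromo-3,7-dimethylocta-2,6-diene | CC(C)=CCC/C(C)=C/CBr | starting material
2 | ethynyl(triisopropyl)silane | C#C[Si](C(C)C)(C(C)C)C(C)C | starting material
3 | (E)-(5,9-dimethyldeca-4,8-dien-1-yn-1-yl)triisopropylsilane | CC(C)=CCC/C(C)=C/CC#C[Si](C(C)C)(C(C)C)C(C)C | intermediate
4 | (2E,6E)-2,6-dimethyl-10-(triisopropylsilyl)deca-2,6-dien-9-yn-1-ol | OC/C(C)=C/CC/C(C)=C/CC#C[Si](C(C)C)(C(C)C)C(C)C | intermediate
5 | [(4E,8E)-10-bromo-5,9-dimethyldeca-4,8-dien-1-yn-1-yl]triisopropylsilane | BrC/C(C)=C/CC/C(C)=C/CC#C[Si](C(C)C)(C(C)C)C(C)C | intermediate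
6 | 1-(trimethylsilyl)propyne | CC#C[Si](C)(C)C | starting material
7 | 3-lithio-1-(trimethylsilyl)propyne | [Li]CC#C[Si](C)(C)C | intermediate (not isolated)
8 | (4E,8E)-5,9-dimethyl-1-(triisopropylsilyl)-13-(trimethylsilyl)trideca-4,8-diene-1,12-diyne | C[Si](C)(C)C#CCC/C(C)=C/CC/C(C)=C/CC#C[Si](C(C)C)(C(C)C)C(C)C | intermediate
9 | [(4E,8E)-5,9-dimethyltrideca-4,8-diene-1,12-diyn-1-yl]triisopropylsilane | C#CCC/C(C)=C/CC/C(C)=C/CC#C[Si](C(C)C)(C(C)C)C(C)C | intermediate
10 | 4-methylpent-3-enoic acid | CC(C)=CCC(=O)O | starting material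
11 | N,O-dimethylhydroxylamine hydrochloride | CNOC.Cl | starting material
12 | N-methoxy-N,4-dimethylpent-3-enamide | CC(C)=CCC(=O)N(C)OC | intermediate
13 | lithium acetylide of 9 | [Li]C#CCC/C(C)=C/CC/C(C)=C/CC#C[Si](C(C)C)(C(C)C)C(C)C | intermediate (not isolated)
14 | (10E,14E)-2,10,14-trimethyl-18-(triisopropylsilyl)octadeca-2,10,14-triene-6,17-diyn-5-one | CC(C)=CCC(=O)C#CCC/C(C)=C/CC/C(C)=C/CC#C[Si](C(C)C)(C(C)C)C(C)C | intermediate
15 | (5R,10E,14E)-2,10,14-trimethyl-18-(triisopropylsilyl)octadeca-2,10,14-triene-6,17-diyn-5-ol | CC(C)=CC[C@@H](O)C#CCC/C(C)=C/CC/C(C)=C/CC#C[Si](C(C)C)(C(C)C)C(C)C | intermediate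
16 | (5R,6Z,10E,14E)-2,10,14-trimethyl-6-(tributylstannyl)-18-(triisopropylsilyl)octadeca-2,6,10,14-tetraen-17-yn-5-ol | CC(C)=CC[C@@H](O)/C(=C/CC/C(C)=C/CC/C(C)=C/CC#C[Si](C(C)C)(C(C)C)C(C)C)[Sn](CCCC)(CCCC)CCCC | intermediate
17 | (5R,6Z,10E,14E)-6-iodo-2,10,14-trimethyl-18-(triisopropylsilyl)octadeca-2,6,10,14-tetraen-17-yn-5-ol | CC(C)=CC[C@@H](O)/C(I)=C/CC/C(C)=C/CC/C(C)=C/CC#C[Si](C(C)C)(C(C)C)C(C)C | intermediate
18 | (tributylstannyl)methanol | OC[Sn](CCCC)(CCCC)CCCC | starting material
19 | (5R,6E,10E,14E)-6-(hydroxymethyl)-2,10,14-trimethyl-18-(triisopropylsilyl)octadeca-2,6,10,14-tetraen-17-yn-5-ol | CC(C)=CC[C@@H](O)/C(CO)=C/CC/C(C)=C/CC/C(C)=C/CC#C[Si](C(C)C)(C(C)C)C(C)C | intermediate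
20 | (4R,5E)-5-[(4E,8E)-4,8-dimethyl-12-(triisopropylsilyl)dodeca-4,8-dien-11-yn-1-ylidene]-2,2-dimethyl-4-(3-methylbut-2-en-1-yl)-1,3-dioxane | CC(C)=CC[C@@H](OC1(C)C)/C(CO1)=C/CC/C(C)=C/CC/C(C)=C/CC#C[Si](C(C)C)(C(C)C)C(C)C | intermediate
21 | (4R,5E)-5-[(4E,8E)-4,8-dimethyldodeca-4,8-dien-11-yn-1-ylidene]-2,2-dimethyl-4-(3-methylbut-2-en-1-yl)-1,3-dioxane | CC(C)=CC[C@@H](OC1(C)C)/C(CO1)=C/CC/C(C)=C/CC/C(C)=C/CC#C | intermediate
22 | 2-methylfuran | Cc1ccco1 | starting material
23 | 2-methyl-6-(side chain)oxepine, side chain as in 25 | CC(C)=CC[C@@H](OC1(C)C)/C(CO1)=C/CC/C(C)=C/CC/C(C)=C/CC2=COC(C)=CC=C2 | intermediate (not isolated)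
24 | 1-methyl-5-(side chain)-7-oxabicyclo[4.1.0]hepta-2,4-diene, side chain as in 25, epoxide carbons unassigned | CC(C)=CC[C@@H](OC1(C)C)/C(CO1)=C/CC/C(C)=C/CC/C(C)=C/CC2=CC=CC3(C)OC23 | intermediate (not isolated)
25 | 2-{(2E,6E,10E)-10-[(4R)-2,2-dimethyl-4-(3-methylbut-2-en-1-yl)-1,3-dioxan-5-ylidene]-3,7-dimethyldeca-2,6-dien-1-yl}-6-methylphenol | CC(C)=CC[C@@H](OC1(C)C)/C(CO1)=C/CC/C(C)=C/CC/C(C)=C/Cc2cccc(C)c2O | intermediate
26 | 2-[(2E,6E,10E,12R)-12-hydroxy-11-(hydroxymethyl)-3,7,15-trimethylhexadeca-2,6,10,14-tetraen-1-yl]-6-methylphenol | CC(C)=CC[C@@H](O)/C(CO)=C/CC/C(C)=C/CC/C(C)=C/Cc1cccc(C)c1O | intermediate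
27 | 2-[(2E,6E,10E,12R)-12-hydroxy-11-(hydroxymethyl)-3,7,15-trimethylhexadeca-2,6,10,14-tetraen-1-yl]-6-methylcyclohexa-2,5-diene-1,4-dione | CC(C)=CC[C@@H](O)/C(=C/CC/C(C)=C/CC/C(C)=C/CC1=CC(=O)C=C(C)C1=O)CO | target

## Step count and risks

Total step count: 16. Longest linear sequence: 15 steps (steps 1–5 and 7–16; step 6 makes the Weinreb amide on a one-step branch).

**Step 14 (Proposed new method).** Several processes could defeat it:
- protodeauration after the first C–C bond (plain hydroarylation of the furan) or addition of a second furan, outrunning furan ring-opening;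
- attack through the methyl-bearing furan carbon;
- gold-triggered isomerisation of the skipped enyne;
- acid-promoted cyclisation of the new phenol onto the C2′ alkene.

The fallback uses known chemistry and forms the same two ring bonds by a Diels–Alder reaction. It sets out from 21. Deprotonation with n-BuLi in THF at −78 °C gives lithium acetylide F1, and formylation with DMF (inverse quench into aqueous KH2PO4) gives ynal F2. Separately, commercial (E)-4-methoxypent-3-en-2-one is converted with LiN(i-Pr)2 and Me3SiCl into (E)-4-methoxy-2-(trimethylsilyloxy)penta-1,3-diene F3. Heating F2 with F3 in toluene at 80 °C should give cycloadduct F4, in which the nucleophilic CH2 terminus of the diene is bonded to the chain-bearing alkyne carbon. K2CO3 in MeOH then removes the silyl group and eliminates methanol to give 4-hydroxy-2-methyl-6-alkylbenzaldehyde F5. Dakin oxidation (H2O2, NaOH, THF/H2O, 0 °C) gives hydroquinone F6, and Ag2O in Et2O gives quinone acetonide F7. Acetal hydrolysis (AcOH/THF/H2O, 25 °C) rejoins the route at 27.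

**Step 9.** Site and regiocontrol could be lost: hydrostannation of the silyl-capped alkyne could compete, tin could be delivered to the distal carbon, or the stannane could protodestannylate on purification. The fallback sets out from 15 and uses a magnesium-alkoxide-directed anti-carbomagnesiation. (Isopropoxydimethylsilyl)methylmagnesium chloride F8 is made from commercial (chloromethyl)(isopropoxy)dimethylsilane and Mg in THF. With CuI (10 mol %) it should add its carbon to the alkyne carbon next to the carbinol, the magnesium ending anti and chelated by the alkoxide. Protonation gives allylsilane F9 with the same alkene geometry as 19. Tamao–Fleming oxidation (H2O2, KF, KHCO3, THF/MeOH) then rejoins the route at 19, bypassing steps 9–11.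

**Step 11.** Slow transmetalation of the α-hydroxy stannane could let protodeiodination or intramolecular Heck-type carbopalladation of the polyene compete. The fallback sets out from 17. Palladium-catalysed methoxycarbonylation (PdCl2(PPh3)2, CO 1 atm, MeOH, Et3N, 50 °C) gives methyl ester F10 with retention of geometry. Reduction with i-Bu2AlH in CH2Cl2 at −78 °C rejoins the route at 19.

## Further compounds

F1 | step 14 | lithium acetylide of 21 | CC(C)=CC[C@@H](OC1(C)C)/C(CO1)=C/CC/C(C)=C/CC/C(C)=C/CC#C[Li]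
F2 | step 14 | ynal, (5E,9E)-6,10-dimethyl-13-[(4R,5E)-2,2-dimethyl-4-(3-methylbut-2-en-1-yl)-1,3-dioxan-5-ylidene]trideca-5,9-dien-2-ynal | CC(C)=CC[C@@H](OC1(C)C)/C(CO1)=C/CC/C(C)=C/CC/C(C)=C/CC#CC=O
F3 | step 14 | (E)-4-methoxy-2-(trimethylsilyloxy)penta-1,3-diene | CO/C(C)=C/C(=C)O[Si](C)(C)C
F4 | step 14 | Diels–Alder adduct, 6-methoxy-6-methyl-2-(side chain)-4-(trimethylsilyloxy)cyclohexa-1,4-diene-1-carbaldehyde | CC(C)=CC[C@@H](OC1(C)C)/C(CO1)=C/CC/C(C)=C/CC/C(C)=C/CC2=C(C=O)C(C)(OC)C=C(O[Si](C)(C)C)C2
F5 | step 14 | 4-hydroxy-2-methyl-6-(side chain)benzaldehyde | CC(C)=CC[C@@H](OC1(C)C)/C(CO1)=C/CC/C(C)=C/CC/C(C)=C/Cc2cc(O)cc(C)c2C=O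
F6 | step 14 | 2-methyl-6-(side chain)benzene-1,4-diol | CC(C)=CC[C@@H](OC1(C)C)/C(CO1)=C/CC/C(C)=C/CC/C(C)=C/Cc2cc(O)cc(C)c2O
F7 | step 14 | acetonide of 27, 2-methyl-6-(side chain)cyclohexa-2,5-diene-1,4-dione | CC(C)=CC[C@@H](OC1(C)C)/C(CO1)=C/CC/C(C)=C/CC/C(C)=C/CC2=CC(=O)C=C(C)C2=O
F8 | step 9 | (isopropoxydimethylsilyl)methylmagnesium chloride | CC(C)O[Si](C)(C)C[Mg]Cl
F9 | step 9 | (5R,6Z,10E,14E)-6-[(isopropoxydimethylsilyl)methyl]-2,10,14-trimethyl-18-(triisopropylsilyl)octadeca-2,6,10,14-tetraen-17-yn-5-ol | CC(C)=CC[C@@H](O)/C(C[Si](C)(C)OC(C)C)=C/CC/C(C)=C/CC/C(C)=C/CC#C[Si](C(C)C)(C(C)C)C(C)C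
F10 | step 11 | methyl (2Z,6E,10E)-2-[(1R)-1-hydroxy-4-methylpent-3-en-1-yl]-6,10-dimethyl-14-(triisopropylsilyl)tetradeca-2,6,10-trien-13-ynoate | CC(C)=CC[C@@H](O)/C(C(=O)OC)=C/CC/C(C)=C/CC/C(C)=C/CC#C[Si](C(C)C)(C(C)C)C(C)C
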